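| setting | dusk | autumn | flask |
|---|---|---|---|
| left-handed substrate | 0.031 M | 0.031 M | 0.031 M |
| right-handed substrate | 0.031 M | 0.031 M | 0.031 M |
| solid reagent | 0.0372 M | 0.025 M | 0.0372 M |
| catalyst | 0.31 mM | 0.31 mM | 0.31 mM |
| remark | the very flask that is asked about, followed so far | run made earlier |  |
| time |  |  | 80 min |

- dusk (time / min: left-handed product / %, left-handed substrate / %): 0.417: 2.1, 49.0; 1.33: 2.0, 49.5; 2.50: 1.4, 45.2; 4.00: 4.4, 44.0; 5.00: 6.2, 40.8; 6.00: 9.2, 39.9
- autumn (time / min: left-handed product / %, left-handed substrate / %): 5.00: 5.6, 40.7; 10.0: 13.9, 29.8; 15.0: 20.0, 21.9; 20.0: 19.5, 20.0; 25.0: 16.8, 21.9; 30.0: 20.9, 19.3

(scatter of a reading: 1 percentage point)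

- how much left-handed product there is at 80 min, in percent of the left-handed substrate and right-handed substrate together charged
- the change that raises the amount of left-handed product at 80 min, in percent of the left-handed substrate and right-handed substrate together charged most ("none" if none brings more than 2 percentage points) (cedar / larch / elm / none)
- amount of left-handed product at 80 min, in percent of the left-handed substrate and right-handed substrate together charged, after larch

- cedar: doubling the dissolution coefficient of the solid reagent, all else as stated
- larch: doubling the amount of catalyst, all else as stated
- elm: doubling the solubility of the solid reagent, all else as stated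

- catalyst is single-handed; left-handed substrate and right-handed substrate are mirror images of each other, charged as a racemate, each of them at the stated concentration
- solid, in amounts per volume of the solution: solid reagent
- at the start none of the solid reagent is in solution

Left-handed substrate is left over in the autumn flask: it still reads 19.3% at 30.0 min, while left-handed product has hovered near one level since 15.0 min. The bench guess is a limiting reagent, the solid reagent, charged in autumn at 40.3% of both substrates together. The level readings average 19.3%, and that gives the yield on reagent, left-handed product at the stop per reagent charged, both as fractions of the substrates: 0.479.

The dusk flask holds 60.0%, so this reckoning gives 28.7%. The rule has two borders. The reagent must stay below the substrates, and in dusk it does. The stop must also come in time: at 5.00 min dusk reads 6.2% against 5.6% in autumn, so at that pace dusk needs about 22.3 min, shorter than the time asked. So in dusk a speed change should bring the stop earlier, not higher, and larch should stay at 28.7%.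

The forecast gives 28%, best change none, and 28% after larch, a little below this reckoning, on its own grounds: “the plateau looks like reagent exhaustion rather than catalyst death”.

The flask gives 30.0%, best change none, and 30.0% after larch.

    partner + catalyst + left-handed substrate → catalyst + left-handed product (k = 670 M⁻² s⁻¹)
    partner + catalyst + right-handed substrate → catalyst + right-handed product (k = 170 M⁻² s⁻¹)
    solid reagent ⇌ partner, rate k3*(cs3 - [partner]) while solid is left; crystals form when [partner] > cs3 (solubility = 21.0 mM, k = 0.00210 s⁻¹)
    left-handed product ⇌ right-handed product (k = 0.0190 s⁻¹)

In the dusk flask, solid reagent dissolved into partner, and partner with catalyst turned both substrates into products while solid stood: at 8.00 min solid reagent is 53.1% of its own charge and left-handed product 10.3%. By 40.0 min solid reagent is 0%, and left-handed product, at 30.0% at the asked time, stands level with right-handed product. The yield on reagent had promised 28.7%. A neighbour flask, charged like dusk except for its solid reagent, holds 15.0% of the substrates in reagent, so 0.479 promises 7.18%, and at the asked time that neighbour stands at 7.50%.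

The data come from a simulation for substances that don't exist.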